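**Plan**

- Retrosynthesis: the three phenols are masked as MOM ethers and the C3 aldehyde is traced back to an ethyl ester. The furan is cut at C3–C3a and O1–C2, giving an O-aryl oxime ether, which is cut at C=N, then at N–O, then at the two aryl–prenyl bonds.
- Enabling feature: O1 and C3a sit on neighbouring carbons of ring A (C7a and C3a), C2 carries ring B and C3 carries the formyl carbon. A ring A aryloxyamine and a ring B aroylacetate therefore hold every atom of the furan.
- Forward: aryloxyamine 8 from resorcinol (steps 1–4) and keto ester 15 from 4,6-dibromoresorcinol (steps 5–8) are condensed in step 9. The furan, the only ring made, closes in step 10; reduction, oxidation and MOM removal follow (steps 11–13).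
- Stereochemistry: the target has no stereocentre and no alkene with geometry; the oxime geometry of 16 is erased in step 10.

Key step: step 10

Remark: MOM = methoxymethyl, prenyl = 3-methylbut-2-en-1-yl. Oxime ether 16 is drawn as the E isomer expected to predominate; the Z isomer and the enamine tautomer should enter step 10 equally well.

**Route**

Step 1
Reactants: 1 resorcinol
Product: 2 1,3-bis(methoxymethoxy)benzene
Conditions: MOMCl, i-Pr2NEt, CH2Cl2, 0 °C → rt
Reagents that add atoms: chloromethyl methyl ether, COCCl
Why: O-alkylation of both phenols with an α-chloro ether under amine base (MOM acetal protection) installs the groups that later direct lithiation.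

Step 2
Reactants: 2 1,3-bis(methoxymethoxy)benzene, 3 prenyl bromide
Product: 5 1,3-bis(methoxymethoxy)-2-prenylbenzene, via 2,6-bis(methoxymethoxy)phenyllithium 4 (not isolated)
Conditions: n-BuLi, THF, 0 °C; then prenyl bromide, −78 °C → rt
Reagents that add atoms: none
Why: Directed ortho-metalation, in which the two MOM ethers cooperate to place lithium at C2, followed by SN2 alkylation of the aryllithium at the primary allylic carbon.

Step 3
Reactants: 5 1,3-bis(methoxymethoxy)-2-prenylbenzene
Product: 6 3-(methoxymethoxy)-2-prenylphenol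
Conditions: conc. HCl (cat.), MeOH, 0 °C → rt, stopped at partial conversion; recovered 5 recycled
Reagents that add atoms: none
Why: Acid-catalysed acetal exchange with methanol removes one of the two equivalent MOM groups when stopped early, so only one mono-phenol can form, and the dilute acid at ambient temperature should not add the new phenol across the prenyl alkene.

Step 4
Reactants: 6 3-(methoxymethoxy)-2-prenylphenol
Product: 8 O-[3-(methoxymethoxy)-2-prenylphenyl]hydroxylamine, via sodium 3-(methoxymethoxy)-2-prenylphenoxide 7 (not isolated)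
Conditions: NaH, DMF, 0 °C; then O-(2,4-dinitrophenyl)hydroxylamine, 0 °C → rt
Reagents that add atoms: O-(2,4-dinitrophenyl)hydroxylamine, NOc1ccc(cc1[N+](=O)[O-])[N+](=O)[O-]
Why: Electrophilic amination of a phenoxide, in which the oxygen nucleophile attacks the nitrogen of the reagent and expels the stabilised 2,4-dinitrophenoxide; the product is used at once as the free base.

Step 5
Reactants: 9 4,6-dibromoresorcinol
Product: 10 1,5-dibromo-2,4-bis(methoxymethoxy)benzene
Conditions: MOMCl, i-Pr2NEt, CH2Cl2, 0 °C → rt
Reagents that add atoms: chloromethyl methyl ether, COCCl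
Why: MOM acetal protection of both phenols by O-alkylation, as in step 1.

Step 6
Reactants: 10 1,5-dibromo-2,4-bis(methoxymethoxy)benzene, 3 prenyl bromide
Product: 12 1-bromo-2,4-bis(methoxymethoxy)-5-prenylbenzene, via 5-bromo-2,4-bis(methoxymethoxy)phenyllithium 11 (not isolated)
Conditions: n-BuLi (1 equiv), THF, −78 °C; then prenyl bromide, −78 °C → rt
Reagents that add atoms: none
Why: Single bromine–lithium exchange on the symmetric dibromide (the aryllithium is stabilised by the ortho MOM ether and a second exchange is disfavoured) followed by SN2 allylation, which fixes prenyl at the future C5' without any regiochemical ambiguity.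

Step 7
Reactants: 12 1-bromo-2,4-bis(methoxymethoxy)-5-prenylbenzene
Product: 14 1-[2,4-bis(methoxymethoxy)-5-prenylphenyl]ethan-1-one, via 2,4-bis(methoxymethoxy)-5-prenylphenyllithium 13 (not isolated)
Conditions: n-BuLi, THF, −78 °C; then N-methoxy-N-methylacetamide, −78 → 0 °C; then H2O
Reagents that add atoms: N-methoxy-N-methylacetamide, CON(C)C(C)=O
Why: Bromine–lithium exchange and Weinreb ketone synthesis, in which the chelated tetrahedral adduct prevents over-addition and releases the methyl ketone on quench.

Step 8
Reactants: 14 1-[2,4-bis(methoxymethoxy)-5-prenylphenyl]ethan-1-one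
Product: 15 ethyl 3-[2,4-bis(methoxymethoxy)-5-prenylphenyl]-3-oxopropanoate
Conditions: NaH, (EtO)2CO, THF, reflux; then AcOH
Reagents that add atoms: diethyl carbonate, CCOC(=O)OCC
Why: Crossed Claisen condensation of the ketone enolate with diethyl carbonate, driven to completion by deprotonation of the β-keto ester formed.

Step 9
Reactants: 8 O-[3-(methoxymethoxy)-2-prenylphenyl]hydroxylamine, 15 ethyl 3-[2,4-bis(methoxymethoxy)-5-prenylphenyl]-3-oxopropanoate
Product: 16 ethyl (3E)-3-[2,4-bis(methoxymethoxy)-5-prenylphenyl]-3-{[3-(methoxymethoxy)-2-prenylphenoxy]imino}propanoate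
Conditions: AcOH (cat.), MgSO4, EtOH, 40 °C
Reagents that add atoms: none
Why: Oxime ether formation, in which the α-effect nitrogen condenses with the ketone carbonyl and not the ester, and the arylated oxygen cannot close to an isoxazolone.

Step 10
Reactants: 16 ethyl (3E)-3-[2,4-bis(methoxymethoxy)-5-prenylphenyl]-3-{[3-(methoxymethoxy)-2-prenylphenoxy]imino}propanoate
Product: 19 ethyl 2-[2,4-bis(methoxymethoxy)-5-prenylphenyl]-6-(methoxymethoxy)-7-prenylbenzofuran-3-carboxylate, via N-trifluoroacetyl enamide 17 (not isolated), via trifluoroacetamido dihydrobenzofuran 18 (not isolated)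
Conditions: (CF3CO)2O, DMAP, CH2Cl2, 0 °C → rt
Reagents that add atoms: none
Why: N-Trifluoroacetylation of the oxime nitrogen and loss of the ester-activated α-proton give the N-acyl-N-aryloxy enamine 17, whose weak N–O bond breaks in a [3,3] sigmatropic shift that joins the ester α-carbon (C3) to the free ortho carbon of ring A (C3a). Tautomerisation of the resulting cyclohexadienone restores the phenol, which adds to the N-acylimine carbon (O1–C2) in a 5-exo-trig closure to give aminal 18, and DMAP-assisted elimination of trifluoroacetamide across C2–C3 aromatises the furan. The closest known reaction type is the acylation-triggered rearrangement of O-aryl oxime ethers to benzofurans, the oxygen counterpart of the Fischer indole synthesis, which is also known for oxime ethers of 1,3-dicarbonyl compounds. No stereocentre remains in 19, so the two centres of 18 and the oxime geometry of 16 are of no consequence. The step needs site selectivity between the two ortho carbons of ring A, and the prenyl group secures it: bond formation at the prenyl-bearing carbon would give a dienone that cannot rearomatise, so only the C–H ortho carbon leads on, which places prenyl at C7 and the MOM ether at C6. The buffered conditions at or below room temperature should leave the MOM acetals and the prenyl alkenes untouched.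

Step 11
Reactants: 19 ethyl 2-[2,4-bis(methoxymethoxy)-5-prenylphenyl]-6-(methoxymethoxy)-7-prenylbenzofuran-3-carboxylate
Product: 20 {2-[2,4-bis(methoxymethoxy)-5-prenylphenyl]-6-(methoxymethoxy)-7-prenylbenzofuran-3-yl}methanol
Conditions: i-Bu2AlH, CH2Cl2, −78 → 0 °C; aq. potassium sodium tartrate
Reagents that add atoms: none
Why: Hydride reduction of the ester to the primary alcohol with i-Bu2AlH, which spares aryl MOM ethers and isolated alkenes; the ester is reduced while ring B O2' is still protected, so no coumestan lactone can form.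

Step 12
Reactants: 20 {2-[2,4-bis(methoxymethoxy)-5-prenylphenyl]-6-(methoxymethoxy)-7-prenylbenzofuran-3-yl}methanol
Product: 21 2-[2,4-bis(methoxymethoxy)-5-prenylphenyl]-6-(methoxymethoxy)-7-prenylbenzofuran-3-carbaldehyde
Conditions: MnO2, CH2Cl2, rt
Reagents that add atoms: none
Why: MnO2 oxidation of an activated (heterobenzylic) alcohol stops at the aldehyde and does not touch the prenyl groups.

Step 13
Reactants: 21 2-[2,4-bis(methoxymethoxy)-5-prenylphenyl]-6-(methoxymethoxy)-7-prenylbenzofuran-3-carbaldehyde
Product: 22 eryvarin Q, 2-(2,4-dihydroxy-5-prenylphenyl)-6-hydroxy-7-prenylbenzofuran-3-carbaldehyde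
Conditions: 2 M aq. HCl, THF, 45 °C
Reagents that add atoms: none
Why: Acid hydrolysis of the three MOM acetals; aqueous THF without methanol avoids acetal formation at the aldehyde, and the moderate acidity and temperature are chosen to limit addition of the freed phenols to the prenyl alkenes.

**Compound list**

1 | resorcinol (benzene-1,3-diol) | Oc1cccc(O)c1 | starting material
2 | 1,3-bis(methoxymethoxy)benzene | COCOc1cccc(OCOC)c1 | intermediate
3 | prenyl bromide (1-bromo-3-methylbut-2-ene) | CC(C)=CCBr | starting material
4 | 2,6-bis(methoxymethoxy)phenyllithium (not isolated) | [Li]c1c(OCOC)cccc1OCOC | intermediate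
5 | 1,3-bis(methoxymethoxy)-2-prenylbenzene | COCOc1cccc(OCOC)c1CC=C(C)C | intermediate
6 | 3-(methoxymethoxy)-2-prenylphenol | COCOc1cccc(O)c1CC=C(C)C | intermediate
7 | sodium 3-(methoxymethoxy)-2-prenylphenoxide (not isolated) | [Na+].[O-]c1cccc(OCOC)c1CC=C(C)C | intermediate
8 | O-[3-(methoxymethoxy)-2-prenylphenyl]hydroxylamine | NOc1cccc(OCOC)c1CC=C(C)C | intermediate
9 | 4,6-dibromoresorcinol (4,6-dibromobenzene-1,3-diol) | Oc1cc(O)c(Br)cc1Br | starting material
10 | 1,5-dibromo-2,4-bis(methoxymethoxy)benzene | COCOc1cc(OCOC)c(Br)cc1Br | intermediate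
11 | 5-bromo-2,4-bis(methoxymethoxy)phenyllithium (not isolated) | [Li]c1cc(Br)c(OCOC)cc1OCOC | intermediate
12 | 1-bromo-2,4-bis(methoxymethoxy)-5-prenylbenzene | COCOc1cc(OCOC)c(CC=C(C)C)cc1Br | intermediate
13 | 2,4-bis(methoxymethoxy)-5-prenylphenyllithium (not isolated) | [Li]c1cc(CC=C(C)C)c(OCOC)cc1OCOC | intermediate
14 | 1-[2,4-bis(methoxymethoxy)-5-prenylphenyl]ethan-1-one | CC(=O)c1cc(CC=C(C)C)c(OCOC)cc1OCOC | intermediate
15 | ethyl 3-[2,4-bis(methoxymethoxy)-5-prenylphenyl]-3-oxopropanoate | CCOC(=O)CC(=O)c1cc(CC=C(C)C)c(OCOC)cc1OCOC | intermediate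
16 | ethyl (3E)-3-[2,4-bis(methoxymethoxy)-5-prenylphenyl]-3-{[3-(methoxymethoxy)-2-prenylphenoxy]imino}propanoate | CCOC(=O)C/C(=N\Oc1cccc(OCOC)c1CC=C(C)C)c1cc(CC=C(C)C)c(OCOC)cc1OCOC | intermediate
17 | ethyl 3-[2,4-bis(methoxymethoxy)-5-prenylphenyl]-3-{N-[3-(methoxymethoxy)-2-prenylphenoxy]-2,2,2-trifluoroacetamido}prop-2-enoate (not isolated, alkene geometry not defined) | CCOC(=O)C=C(N(Oc1cccc(OCOC)c1CC=C(C)C)C(=O)C(F)(F)F)c1cc(CC=C(C)C)c(OCOC)cc1OCOC | intermediate
18 | ethyl 2-[2,4-bis(methoxymethoxy)-5-prenylphenyl]-6-(methoxymethoxy)-7-prenyl-2-(2,2,2-trifluoroacetamido)-2,3-dihydrobenzofuran-3-carboxylate (not isolated, racemic mixture of diastereomers) | CCOC(=O)C1c2ccc(OCOC)c(CC=C(C)C)c2OC1(NC(=O)C(F)(F)F)c1cc(CC=C(C)C)c(OCOC)cc1OCOC | intermediate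
19 | ethyl 2-[2,4-bis(methoxymethoxy)-5-prenylphenyl]-6-(methoxymethoxy)-7-prenylbenzofuran-3-carboxylate | CCOC(=O)c1c(-c2cc(CC=C(C)C)c(OCOC)cc2OCOC)oc2c(CC=C(C)C)c(OCOC)ccc12 | intermediate
20 | {2-[2,4-bis(methoxymethoxy)-5-prenylphenyl]-6-(methoxymethoxy)-7-prenylbenzofuran-3-yl}methanol | OCc1c(-c2cc(CC=C(C)C)c(OCOC)cc2OCOC)oc2c(CC=C(C)C)c(OCOC)ccc12 | intermediate
21 | 2-[2,4-bis(methoxymethoxy)-5-prenylphenyl]-6-(methoxymethoxy)-7-prenylbenzofuran-3-carbaldehyde | O=Cc1c(-c2cc(CC=C(C)C)c(OCOC)cc2OCOC)oc2c(CC=C(C)C)c(OCOC)ccc12 | intermediate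
22 | eryvarin Q, 2-(2,4-dihydroxy-5-prenylphenyl)-6-hydroxy-7-prenylbenzofuran-3-carbaldehyde | CC(C)=CCc1cc(-c2oc3c(CC=C(C)C)c(O)ccc3c2C=O)c(O)cc1O | target

**Count**

Total step count: 13. Longest linear sequence: 9 steps (steps 1–4 or steps 5–8, followed by steps 9–13).

**Steps most likely to fail**

Step 4. Transfer of the amino group to the phenoxide oxygen may be outrun by attack of the phenoxide on the dinitrophenyl ring of the reagent, or the free aryloxyamine may decompose during isolation. The fallback makes the aryl–O–N bond from the aryl side by Chan–Lam coupling. It sets out from phenol 6, which with Tf2O and pyridine in CH2Cl2 should give 3-(methoxymethoxy)-2-prenylphenyl trifluoromethanesulfonate F1. Miyaura borylation (B2pin2, PdCl2(dppf), KOAc, dioxane, 80 °C) should give 2-[3-(methoxymethoxy)-2-prenylphenyl]-4,4,5,5-tetramethyl-1,3,2-dioxaborolane F2. Oxidative removal of pinacol (NaIO4, NH4OAc, acetone–water) should free [3-(methoxymethoxy)-2-prenylphenyl]boronic acid F3. Coupling with N-hydroxyphthalimide (CuCl, pyridine, 1,2-dichloroethane, air, rt) should give 2-[3-(methoxymethoxy)-2-prenylphenoxy]isoindoline-1,3-dione F4. Hydrazine hydrate in CH2Cl2–MeOH then releases aryloxyamine 8, where the route is rejoined.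

Step 10. The vinylogous carbamate character of the enamine tautomer may divert trifluoroacetylation to the α-carbon, the sequence may stall at the aminal, or MOM groups may be lost if trifluoroacetic acid is not fully buffered. The fallback removes the ester from the rearrangement substrate and adds the formyl carbon afterwards. It sets out from aryloxyamine 8 and methyl ketone 14, which condense (AcOH cat., EtOH) to (1E)-1-[2,4-bis(methoxymethoxy)-5-prenylphenyl]ethan-1-one O-[3-(methoxymethoxy)-2-prenylphenyl]oxime F5. This is the simple aryl methyl ketone oxime ether for which the (CF3CO)2O/DMAP rearrangement is best established. It should give 2-[2,4-bis(methoxymethoxy)-5-prenylphenyl]-6-(methoxymethoxy)-7-prenylbenzofuran F6. Vilsmeier–Haack formylation (POCl3, DMF, 0 °C → rt, buffered aqueous NaOAc work-up) should then functionalise C3, the enol-ether β-carbon of the 2-arylbenzofuran. This gives aldehyde 21 directly, so steps 11 and 12 are not needed.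

Step 13. Acid-catalysed addition of the liberated phenols across the neighbouring prenyl double bonds (chroman formation) may compete with acetal hydrolysis. The fallback replaces Brønsted-acid hydrolysis by silyl transfer under aprotic, base-buffered conditions. It sets out from 21, which with TMSOTf and 2,2'-bipyridyl in CH3CN at 0 °C should exchange each aryl MOM ether for a silyl ether. The product would be 2-[5-prenyl-2,4-bis(trimethylsilyloxy)phenyl]-7-prenyl-6-(trimethylsilyloxy)benzofuran-3-carbaldehyde F7. Its Si–O bonds are then hydrolysed with water at neutral pH to give eryvarin Q 22, so no strong acid is present while free phenols sit next to the prenyl groups.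

**Further compounds**

F1 | step 4 | 3-(methoxymethoxy)-2-prenylphenyl trifluoromethanesulfonate | COCOc1cccc(OS(=O)(=O)C(F)(F)F)c1CC=C(C)C
F2 | step 4 | 2-[3-(methoxymethoxy)-2-prenylphenyl]-4,4,5,5-tetramethyl-1,3,2-dioxaborolane | COCOc1cccc(B2OC(C)(C)C(C)(C)O2)c1CC=C(C)C
F3 | step 4 | [3-(methoxymethoxy)-2-prenylphenyl]boronic acid | COCOc1cccc(B(O)O)c1CC=C(C)C
F4 | step 4 | 2-[3-(methoxymethoxy)-2-prenylphenoxy]isoindoline-1,3-dione | COCOc1cccc(ON2C(=O)c3ccccc3C2=O)c1CC=C(C)C
F5 | step 10 | (1E)-1-[2,4-bis(methoxymethoxy)-5-prenylphenyl]ethan-1-one O-[3-(methoxymethoxy)-2-prenylphenyl]oxime | C/C(=N\Oc1cccc(OCOC)c1CC=C(C)C)c1cc(CC=C(C)C)c(OCOC)cc1OCOC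
F6 | step 10 | 2-[2,4-bis(methoxymethoxy)-5-prenylphenyl]-6-(methoxymethoxy)-7-prenylbenzofuran | COCOc1cc(OCOC)c(CC=C(C)C)cc1-c1cc2ccc(OCOC)c(CC=C(C)C)c2o1
F7 | step 13 | 2-[5-prenyl-2,4-bis(trimethylsilyloxy)phenyl]-7-prenyl-6-(trimethylsilyloxy)benzofuran-3-carbaldehyde | O=Cc1c(-c2cc(CC=C(C)C)c(O[Si](C)(C)C)cc2O[Si](C)(C)C)oc2c(CC=C(C)C)c(O[Si](C)(C)C)ccc12
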